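**Retrosynthetic overview**
- Monotesone A is reached by removing three aryl silyl ethers from a flavanone, which comes from Wacker oxidation at the benzylic carbon C4 of a (2S)-2-aryl-2H-chromene.
- The plan rests on ring C: C3 is an unsubstituted methylene between the C4 aryl ketone and the C2 stereocentre, so the C3–C4 bond can be made as a C3=C4 alkene by ring-closing metathesis and C4 oxidised afterwards.
- The metathesis substrate, an (S)-1-arylallyl 2-vinylaryl ether, comes from an iridium-catalysed asymmetric allylic etherification that forms the O1–C2 bond and sets C2.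
- The fragments are a 3,5-bis(silyloxy)-2-vinylphenol from 2,4,6-trihydroxybenzaldehyde (ring A) and a ring B cinnamyl methyl carbonate from 3,4-dihydroxybenzaldehyde and prenyl bromide.
- Rings A and B are bought; ring C is the only ring formed, in step 9.

Key step: step 9

Assumption: the (Sa,Sc,Sc) enantiomer of the binaphthol-derived bis(1-phenylethyl)amine phosphoramidite is taken as the one that gives the (S)-ether in step 8; should the sense be the opposite, the (Ra,Rc,Rc) ligand is used and nothing else changes.

**Route**

Step 1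
Reactants: 1 3,4-dihydroxybenzaldehyde; 2 prenyl bromide (1-bromo-3-methylbut-2-ene)
Product: 3 3-hydroxy-4-(3-methylbut-2-enyloxy)benzaldehyde
Conditions: NaHCO3 (1.5 equiv), NaI (0.1 equiv), DMF, 40 °C
Reagents that add atoms: none
Why: The 4-OH, para to the formyl group, is the more acidic phenol, so the weak base forms only its phenoxide, which is alkylated by the allylic bromide (regioselective Williamson ether synthesis).

Step 2
Reactants: 3 3-hydroxy-4-(3-methylbut-2-enyloxy)benzaldehyde
Product: 4 3-(tert-butyldimethylsilyloxy)-4-(3-methylbut-2-enyloxy)benzaldehyde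
Conditions: TBSCl (1.2 equiv), imidazole (2.5 equiv), CH2Cl2, 0 °C to rt
Reagents that add atoms: tert-butyldimethylsilyl chloride, CC(C)(C)[Si](C)(C)Cl
Why: Imidazole-promoted silylation of a free phenol is routine, and the aldehyde and the prenyl ether are inert to it.

Step 3
Reactants: 4 3-(tert-butyldimethylsilyloxy)-4-(3-methylbut-2-enyloxy)benzaldehyde
Product: 5 ethyl (E)-3-[3-(tert-butyldimethylsilyloxy)-4-(3-methylbut-2-enyloxy)phenyl]prop-2-enoate
Conditions: (EtO)2P(O)CH2CO2Et (1.2 equiv), NaH (1.2 equiv), THF, 0 °C to rt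
Reagents that add atoms: triethyl phosphonoacetate, CCOC(=O)CP(=O)(OCC)OCC
Why: Horner–Wadsworth–Emmons olefination of an aromatic aldehyde with the stabilised phosphonate anion should give the (E)-cinnamate, and no free alkoxide is present to attack the aryl silyl ether.

Step 4
Reactants: 5 ethyl (E)-3-[3-(tert-butyldimethylsilyloxy)-4-(3-methylbut-2-enyloxy)phenyl]prop-2-enoate
Product: 7 (E)-3-[3-(tert-butyldimethylsilyloxy)-4-(3-methylbut-2-enyloxy)phenyl]prop-2-en-1-ol, via ring B cinnamaldehyde 6 (not isolated)
Conditions: i-Bu2AlH (2.5 equiv), CH2Cl2, −78 to 0 °C; aqueous KNaC4H4O6 (potassium sodium tartrate) work-up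
Reagents that add atoms: none
Why: i-Bu2AlH reduces the conjugated ester by 1,2-hydride delivery through the aldehyde to the allylic alcohol and leaves the alkenes and the aryl silyl ether alone.

Step 5
Reactants: 7 (E)-3-[3-(tert-butyldimethylsilyloxy)-4-(3-methylbut-2-enyloxy)phenyl]prop-2-en-1-ol
Product: 8 (E)-3-[3-(tert-butyldimethylsilyloxy)-4-(3-methylbut-2-enyloxy)phenyl]prop-2-enyl methyl carbonate
Conditions: ClCO2Me (1.5 equiv), pyridine (3 equiv), CH2Cl2, 0 °C
Reagents that add atoms: methyl chloroformate, COC(=O)Cl
Why: Acylation of the primary allylic alcohol with a chloroformate gives the carbonate leaving group needed for the formation of the iridium allyl complex.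

Step 6
Reactants: 9 2,4,6-trihydroxybenzaldehyde
Product: 10 2,4-bis(tert-butyldimethylsilyloxy)-6-hydroxybenzaldehyde
Conditions: TBSCl (2.1 equiv), imidazole (3.0 equiv), CH2Cl2/DMF (10:1), 0 °C
Reagents that add atoms: tert-butyldimethylsilyl chloride, CC(C)(C)[Si](C)(C)Cl
Why: The 4-OH and one ortho OH are silylated, while the other ortho OH is held in a strong hydrogen bond to the formyl oxygen and should stay free when the silyl chloride is limited to two equivalents (regioselective silylation).

Step 7
Reactants: 10 2,4-bis(tert-butyldimethylsilyloxy)-6-hydroxybenzaldehyde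
Product: 11 3,5-bis(tert-butyldimethylsilyloxy)-2-vinylphenol
Conditions: Ph3PCH3Br (2.6 equiv), n-BuLi (2.5 equiv), THF, 0 °C; then 10, 0 °C to rt; aqueous NH4Cl
Reagents that add atoms: methyltriphenylphosphonium bromide, C[P+](c1ccccc1)(c1ccccc1)c1ccccc1.[Br-]
Why: Wittig methylenation with an excess of the non-stabilised ylide, one equivalent of which is used up in deprotonating the phenol, should convert the salicylaldehyde into the 2-vinylphenol, and an alkoxide-free ylide is chosen so that the aryl silyl ethers are not cleaved.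

Step 8
Reactants: 8 (E)-3-[3-(tert-butyldimethylsilyloxy)-4-(3-methylbut-2-enyloxy)phenyl]prop-2-enyl methyl carbonate; 11 3,5-bis(tert-butyldimethylsilyloxy)-2-vinylphenol (1.2 equiv)
Product: 12 (S)-1-[3-(tert-butyldimethylsilyloxy)-4-(3-methylbut-2-enyloxy)phenyl]allyl 3,5-bis(tert-butyldimethylsilyloxy)-2-vinylphenyl ether
Conditions: [Ir(cod)Cl]2 (2 mol%), (Sa,Sc,Sc)-O,O′-(1,1′-binaphthalene-2,2′-diyl)-N,N-bis(1-phenylethyl)phosphoramidite (4 mol%), pre-activated with n-PrNH2 (THF, 50 °C, volatiles removed); K3PO4 (1.0 equiv), THF, rt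
Reagents that add atoms: none
Why: In this iridium-catalysed asymmetric allylic etherification the carbonate ionises on the cyclometalated iridium–phosphoramidite complex to an allyl complex, which the phenoxide attacks at the aryl-substituted terminus (branched selectivity typical of iridium), and the chiral ligand fixes the face of attack and so sets C2 as (S).

Step 9
Reactants: 12 (S)-1-[3-(tert-butyldimethylsilyloxy)-4-(3-methylbut-2-enyloxy)phenyl]allyl 3,5-bis(tert-butyldimethylsilyloxy)-2-vinylphenyl ether
Product: 13 (2S)-5,7-bis(tert-butyldimethylsilyloxy)-2-[3-(tert-butyldimethylsilyloxy)-4-(3-methylbut-2-enyloxy)phenyl]-2H-chromene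
Conditions: RuCl2(PCy3)2(=CHPh) (first-generation Grubbs catalyst, 5 mol%), degassed CH2Cl2 (0.01 M), 40 °C, dark; then ethyl vinyl ether; chromatography on Et3N-deactivated silica
Reagents that add atoms: none
Why: This is a ring-closing olefin metathesis by the Chauvin mechanism: the ruthenium benzylidene exchanges onto the less hindered monosubstituted alkene of the allylic ether, the new alkylidene adds in a [2+2] sense to the neighbouring styrene, and cycloreversion of the ruthenacyclobutane forms the C3=C4 bond and releases ethylene, whose escape drives the reaction. The closest known reaction type is the ring-closing metathesis of allyl 2-vinylphenyl ethers to 2H-chromenes. Ring C is closed as a six-membered ring from a 1,7-diene whose two alkenes are held close on the arene and the ether oxygen, so closure should outrun intermolecular metathesis at this dilution. No stereocentre is formed, and C2, set in step 8, has no bond made or broken and stays (S). The step needs selectivity for the two terminal alkenes over the trisubstituted prenyl alkene, which the phosphine-only first-generation catalyst does not engage, and the product is kept from light and acid because a 2H-chromene can open electrocyclically to an ortho-quinone methide and reclose with loss of configuration at C2.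

Step 10
Reactants: 13 (2S)-5,7-bis(tert-butyldimethylsilyloxy)-2-[3-(tert-butyldimethylsilyloxy)-4-(3-methylbut-2-enyloxy)phenyl]-2H-chromene
Product: 14 (2S)-5,7-bis(tert-butyldimethylsilyloxy)-2-[3-(tert-butyldimethylsilyloxy)-4-(3-methylbut-2-enyloxy)phenyl]chroman-4-one
Conditions: PdCl2 (10 mol%), CuCl (30 mol%), O2 (1 atm), DMF/H2O (7:1), rt, dark
Reagents that add atoms: water, O
Why: In this Tsuji–Wacker oxidation divalent palladium binds the C3=C4 alkene, water attacks C4 (the benzylic carbon whose developing positive charge is stabilised by O1 and by the 5- and 7-silyloxy groups, and which lies away from the electron-withdrawing allylic C2–O bond), and β-hydride elimination with tautomerisation gives the C4 ketone, while the trisubstituted prenyl alkene binds palladium too weakly to compete and C2 is not touched.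

Step 11
Reactants: 14 (2S)-5,7-bis(tert-butyldimethylsilyloxy)-2-[3-(tert-butyldimethylsilyloxy)-4-(3-methylbut-2-enyloxy)phenyl]chroman-4-one
Product: 15 monotesone A, (2S)-5,7-dihydroxy-2-[3-hydroxy-4-(3-methylbut-2-enyloxy)phenyl]chroman-4-one
Conditions: Et3N·3HF (6 equiv), THF, 0 °C to rt
Reagents that add atoms: none
Why: Fluoride cleaves the three aryl Si–O bonds (desilylation), and the slightly acidic Et3N·3HF should avoid the phenoxide-driven retro-oxa-Michael opening to the chalcone that would racemise C2, while the prenyl ether is left intact.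

**Compound list**
1 | 3,4-dihydroxybenzaldehyde | O=Cc1ccc(O)c(O)c1 | starting material
2 | prenyl bromide (1-bromo-3-methylbut-2-ene) | CC(C)=CCBr | starting material
3 | 3-hydroxy-4-(3-methylbut-2-enyloxy)benzaldehyde | CC(C)=CCOc1ccc(C=O)cc1O | intermediate
4 | 3-(tert-butyldimethylsilyloxy)-4-(3-methylbut-2-enyloxy)benzaldehyde | CC(C)=CCOc1ccc(C=O)cc1O[Si](C)(C)C(C)(C)C | intermediate
5 | ethyl (E)-3-[3-(tert-butyldimethylsilyloxy)-4-(3-methylbut-2-enyloxy)phenyl]prop-2-enoate | CCOC(=O)/C=C/c1ccc(OCC=C(C)C)c(O[Si](C)(C)C(C)(C)C)c1 | intermediate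
6 | (E)-3-[3-(tert-butyldimethylsilyloxy)-4-(3-methylbut-2-enyloxy)phenyl]prop-2-enal (ring B cinnamaldehyde, not isolated) | O=C/C=C/c1ccc(OCC=C(C)C)c(O[Si](C)(C)C(C)(C)C)c1 | intermediate
7 | (E)-3-[3-(tert-butyldimethylsilyloxy)-4-(3-methylbut-2-enyloxy)phenyl]prop-2-en-1-ol | OC/C=C/c1ccc(OCC=C(C)C)c(O[Si](C)(C)C(C)(C)C)c1 | intermediate
8 | (E)-3-[3-(tert-butyldimethylsilyloxy)-4-(3-methylbut-2-enyloxy)phenyl]prop-2-enyl methyl carbonate | COC(=O)OC/C=C/c1ccc(OCC=C(C)C)c(O[Si](C)(C)C(C)(C)C)c1 | intermediate
9 | 2,4,6-trihydroxybenzaldehyde | O=Cc1c(O)cc(O)cc1O | starting material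
10 | 2,4-bis(tert-butyldimethylsilyloxy)-6-hydroxybenzaldehyde | O=Cc1c(O)cc(O[Si](C)(C)C(C)(C)C)cc1O[Si](C)(C)C(C)(C)C | intermediate
11 | 3,5-bis(tert-butyldimethylsilyloxy)-2-vinylphenol | C=Cc1c(O)cc(O[Si](C)(C)C(C)(C)C)cc1O[Si](C)(C)C(C)(C)C | intermediate
12 | (S)-1-[3-(tert-butyldimethylsilyloxy)-4-(3-methylbut-2-enyloxy)phenyl]allyl 3,5-bis(tert-butyldimethylsilyloxy)-2-vinylphenyl ether | CC(C)=CCOc1ccc([C@@H](Oc2cc(O[Si](C)(C)C(C)(C)C)cc(O[Si](C)(C)C(C)(C)C)c2C=C)C=C)cc1O[Si](C)(C)C(C)(C)C | intermediate
13 | (2S)-5,7-bis(tert-butyldimethylsilyloxy)-2-[3-(tert-butyldimethylsilyloxy)-4-(3-methylbut-2-enyloxy)phenyl]-2H-chromene | CC(C)=CCOc1ccc([C@@H]2C=Cc3c(O[Si](C)(C)C(C)(C)C)cc(O[Si](C)(C)C(C)(C)C)cc3O2)cc1O[Si](C)(C)C(C)(C)C | intermediate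
14 | (2S)-5,7-bis(tert-butyldimethylsilyloxy)-2-[3-(tert-butyldimethylsilyloxy)-4-(3-methylbut-2-enyloxy)phenyl]chroman-4-one | CC(C)=CCOc1ccc([C@@H]2CC(=O)c3c(O[Si](C)(C)C(C)(C)C)cc(O[Si](C)(C)C(C)(C)C)cc3O2)cc1O[Si](C)(C)C(C)(C)C | intermediate
15 | monotesone A, (2S)-5,7-dihydroxy-2-[3-hydroxy-4-(3-methylbut-2-enyloxy)phenyl]chroman-4-one | CC(C)=CCOc1ccc([C@@H]2CC(=O)c3c(O)cc(O)cc3O2)cc1O | target

**Step count**
Total: 11 steps. Longest linear sequence: 9 steps (steps 1 to 5, then 8 to 11); the ring A branch (steps 6 and 7) joins at step 8.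

**Steps most likely to fail**

Step 10 (Wacker oxidation). Water may add at C3 instead of C4 if palladium prefers the benzylic carbon. Palladium may also abstract the doubly activated C2–H, which would lead towards aromatised ring C and loss of the C2 configuration. Acid formed in the medium may strip silyl groups early. The fallback sets out from 13 and comes back at 14. Chromene 13 would be treated with catecholborane and [Rh(cod)2]BF4 with 1,4-bis(diphenylphosphino)butane in THF at low temperature. Rhodium-catalysed hydroboration of aryl alkenes places boron at the benzylic carbon, which should give the C4 catechol boronate F1. This would be oxidised in the same flask with NaBO3·4H2O to the flavan-4-ol F2; its mixture of C4 epimers does not matter. Dess–Martin periodinane with NaHCO3 in CH2Cl2 would then give ketone 14. The trisubstituted prenyl alkene should not react with catecholborane under these conditions.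

Step 8 (iridium-catalysed etherification). The phenoxide may attack the unsubstituted allyl terminus and give the linear ether. The ortho-substituted phenoxide may react slowly. The donor-substituted branched ether may ionise again on iridium and lose enantiomeric purity. The fallback sets out from 4 and comes back at 12. Ethynylmagnesium bromide in THF at 0 °C would add to aldehyde 4 to give the racemic propargylic alcohol F3, and Ac2O, Et3N and catalytic DMAP would give the propargylic acetate F4. A copper–pybox catalysed propargylic etherification with phenol 11 (CuOTf·0.5C6H6, the Ph-pybox enantiomer that gives the (S)-ether, i-Pr2NEt) runs through a copper allenylidene, so both enantiomers of F4 should converge on the (S)-propargyl ether F5. Semi-hydrogenation of the terminal alkyne (H2, Pd on CaCO3 poisoned with Pb(OAc)2, quinoline) would then give diene 12.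

Step 9 (ring-closing metathesis). The catalyst may load on the allyl ether alkene and then fail to engage the di-ortho-substituted, donor-rich styrene. Ruthenium hydrides may move the allyl ether double bond. The chromene may racemise by electrocyclic ring opening during the longer reaction time. A change to a second-generation catalyst alone is not counted as a fallback. The fallback closes ring C at the C4–C4a bond instead; it sets out from 4, through F3 and F4 as above, and comes back at 13. Benzene-1,3,5-triol would be silylated with two equivalents of TBSCl and imidazole to the symmetric 3,5-bis(tert-butyldimethylsilyloxy)phenol F6. The same copper–pybox etherification of acetate F4 with F6 would give the (S)-propargyl 3,5-bis(silyloxy)phenyl ether F7. Ph3PAuNTf2 (2 mol%) in CH2Cl2 at rt should then bring about a 6-endo-dig hydroarylation at either of the two equivalent ortho carbons, which gives chromene 13 without touching C2.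

Further compounds
F1 | step 10 | (2S)-4-(1,3,2-benzodioxaborol-2-yl)-5,7-bis(tert-butyldimethylsilyloxy)-2-[3-(tert-butyldimethylsilyloxy)-4-(3-methylbut-2-enyloxy)phenyl]chromane, mixture at C4 | CC(C)=CCOc1ccc([C@@H]2CC(B5Oc6ccccc6O5)c3c(O[Si](C)(C)C(C)(C)C)cc(O[Si](C)(C)C(C)(C)C)cc3O2)cc1O[Si](C)(C)C(C)(C)C
F2 | step 10 | (2S)-5,7-bis(tert-butyldimethylsilyloxy)-2-[3-(tert-butyldimethylsilyloxy)-4-(3-methylbut-2-enyloxy)phenyl]chroman-4-ol, mixture at C4 | CC(C)=CCOc1ccc([C@@H]2CC(O)c3c(O[Si](C)(C)C(C)(C)C)cc(O[Si](C)(C)C(C)(C)C)cc3O2)cc1O[Si](C)(C)C(C)(C)C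
F3 | step 8 | racemic 1-[3-(tert-butyldimethylsilyloxy)-4-(3-methylbut-2-enyloxy)phenyl]prop-2-yn-1-ol | CC(C)=CCOc1ccc(C(O)C#C)cc1O[Si](C)(C)C(C)(C)C
F4 | step 8 | racemic 1-[3-(tert-butyldimethylsilyloxy)-4-(3-methylbut-2-enyloxy)phenyl]prop-2-ynyl acetate | CC(C)=CCOc1ccc(C(OC(C)=O)C#C)cc1O[Si](C)(C)C(C)(C)C
F5 | step 8 | (S)-1-[3-(tert-butyldimethylsilyloxy)-4-(3-methylbut-2-enyloxy)phenyl]prop-2-ynyl 3,5-bis(tert-butyldimethylsilyloxy)-2-vinylphenyl ether | CC(C)=CCOc1ccc([C@@H](Oc2cc(O[Si](C)(C)C(C)(C)C)cc(O[Si](C)(C)C(C)(C)C)c2C=C)C#C)cc1O[Si](C)(C)C(C)(C)C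
F6 | step 9 | 3,5-bis(tert-butyldimethylsilyloxy)phenol | Oc1cc(O[Si](C)(C)C(C)(C)C)cc(O[Si](C)(C)C(C)(C)C)c1
F7 | step 9 | (S)-1-[3-(tert-butyldimethylsilyloxy)-4-(3-methylbut-2-enyloxy)phenyl]prop-2-ynyl 3,5-bis(tert-butyldimethylsilyloxy)phenyl ether | CC(C)=CCOc1ccc([C@@H](Oc2cc(O[Si](C)(C)C(C)(C)C)cc(O[Si](C)(C)C(C)(C)C)c2)C#C)cc1O[Si](C)(C)C(C)(C)C
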